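**Retrosynthetic overview**

1. C6–Cl comes last, by SN2 on the ring allylic alcohol; the ten-membered ring closes before that through C5–C6 (Nozaki–Hiyama–Kishi).
2. The γ-lactone (C7, C8, C17, C18) comes from a Reformatsky addition to a C8 vinyl ketone followed by iodolactonisation; C6–C8 come from lithiated methoxyallene, which opens a temporary C2–O–C9 lactone.
3. Ring A is made first, by a Diels–Alder reaction of a 1-silyloxy vinylallene (C20=C11=C12–C13=C14–O) with an (E)-2-methyl-4-oxo-enoate (C2 = CHO, C1 with C15, C10, C9 = ester); this forms C10–C11 and C1–C14.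
4. Enabling feature: ring A (C1, C10, C11, C12, C13, C14) carries an exocyclic methylene on C11 next to fusion atom C10, oxygen on C14 next to the quaternary C1, and trans-disposed oxygenated carbons C2 and C9 on C1/C10, which is the imprint of a vinylallene adding to an (E)-enal.
5. Ring order: ring A (step 4), temporary γ-lactone (step 6, opened in step 9), γ-lactone (step 15), ten-membered ring (step 17).

Key step: step 4

Assumptions: briarane numbering is used (lactone carbonyl C18, methyl on C17 = C19; β is the face of the C15 methyl on ring A). The (R)-oxazaborolidinium is assumed to expose the enal face that gives the 1S,10S series; if the sense is the reverse, its antipode is used. Compound 12 is drawn as the open hydroxy ketone although it may rest as its five-membered hemiketal.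

**Step 1**
Reactants: 1 but-3-yn-1-ol
Product: 2 penta-3,4-dien-1-ol
Conditions: (CH2O)n, CuBr, i-Pr2NH, dioxane, reflux
Reagents that add atoms: formaldehyde (as paraformaldehyde), C=O
Why: Crabbé allene homologation (Mannich base, then hydride transfer from the amine) converts the terminal alkyne into the terminal allene; no stereocentre is formed.

**Step 2**
Reactants: 2 penta-3,4-dien-1-ol
Product: 3 penta-3,4-dienal
Conditions: Dess–Martin periodinane, NaHCO3, CH2Cl2, 0 °C; used at once
Reagents that add atoms: none
Why: Buffered Dess–Martin oxidation is non-basic, so the β,γ-allenyl aldehyde should not move into conjugation.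

**Step 3**
Reactants: 3 penta-3,4-dienal
Product: 4 (1E)-tert-butyl(dimethyl)(penta-1,3,4-trien-1-yloxy)silane
Conditions: TBSOTf, Et3N, Et2O, −78 to 0 °C
Reagents that add atoms: tert-butyldimethylsilyl triflate, CC(C)(C)[Si](C)(C)OS(=O)(=O)C(F)(F)F
Why: Soft enolisation and O-silylation at the only enolisable position gives the silyl dienol ether, expected mainly as the (1E) isomer as for crotonaldehyde.

**Step 4**
Reactants: 4 (1E)-tert-butyl(dimethyl)(penta-1,3,4-trien-1-yloxy)silane; 5 ethyl (E)-3-methyl-4-oxobut-2-enoate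
Product: 6 ring A adduct, ethyl 3-(tert-butyldimethylsilyloxy)-2-formyl-2-methyl-6-methylidenecyclohex-4-ene-1-carboxylate (CHO cis to OSi, trans to CO2Et; C1, C10, C14 as in the target)
Conditions: (R)-3,3-diphenyl-1-(o-tolyl)tetrahydropyrrolo[1,2-c][1,3,2]oxazaborole (15 mol %), HNTf2 (12 mol %), CH2Cl2, −78 to −40 °C
Reagents that add atoms: none
Why: Proposed new method: a catalytic enantioselective normal-demand [4+2] cycloaddition in which the s-cis diene C11=C12–C13=C14 of the 1-silyloxy vinylallene adds across C1=C10 of the enal bound through its formyl group to the chiral oxazaborolidinium, concerted but asynchronous with C10–C11 leading; the closest known reaction types are the oxazaborolidinium-catalysed Diels–Alder reactions of 2-substituted enals with silyloxy dienes and the thermal or Lewis-acid Diels–Alder reactions of vinylallenes, which have not been combined. Ring A (C1, C10, C11, C12, C13, C14) closes by intermolecular suprafacial [4+2] cycloaddition. C1 and C10 follow from the (E) geometry of 5 (CHO and CO2Et stay trans) and from the catalyst-shielded enal face (absolute sense); C14 follows from the endo placement of the catalyst-bound formyl group, which puts C14–OSi cis to CHO. The regioselectivity needed (C11 to C10, C14 to C1) is secured by matched polarisation: the C14 oxygen makes the central allene carbon C11 the nucleophilic terminus and the coordinated aldehyde makes C10 the electrophilic one, the ester being the weaker, exo activator. The cumulated C11=C20 bond does not take part and emerges as the exocyclic methylene, and only the (1E) dienol ether can reach the s-cis geometry.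

**Step 5**
Reactants: 6 ring A adduct
Product: 7 hydroxy aldehyde, ethyl 2-formyl-3-hydroxy-2-methyl-6-methylidenecyclohex-4-ene-1-carboxylate (14α-OH)
Conditions: HF·pyridine, pyridine, THF, 0 °C
Reagents that add atoms: none
Why: Acidic fluoride desilylation frees the C14 hydroxyl without the base that would trigger retro-aldol cleavage of the β-hydroxy aldehyde.

**Step 6**
Reactants: 7 hydroxy aldehyde
Product: 9 temporary lactone (trans-fused γ-lactone C2–O–C9(=O); 14α-OH; C2 carries the 4-(trimethylsilyl)but-3-ynyl chain), via hydroxy ester 8 (not isolated)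
Conditions: TMSC≡CCH2CH2MgBr (3 equiv), THF, −78 °C; aq NH4Cl; then PPTS (cat.), CH2Cl2, rt
Reagents that add atoms: [4-(trimethylsilyl)but-3-yn-1-yl]magnesium bromide, C[Si](C)(C)C#CCC[Mg]Br
Why: Chelation-controlled Grignard addition: the magnesium alkoxide of 14-OH chelates the formyl oxygen and the nucleophile enters from the face of the axial C15 methyl (the C10 side is blocked by ring A), giving the 1,3-anti (2S) carbinol, which lactonises onto the trans C9 ester.

**Step 7**
Reactants: 9 temporary lactone
Product: 10 12,13-epoxide of 9 (epoxide cis to 14-OH)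
Conditions: VO(acac)2 (cat.), t-BuOOH, CH2Cl2, 0 °C to rt
Reagents that add atoms: tert-butyl hydroperoxide, CC(C)(C)OO
Why: Hydroxyl-directed vanadium epoxidation of the cyclic dienol oxidises only the proximal C12=C13 bond, syn to 14-OH, which fixes the C13 oxygen cis to the C14 oxygen.

**Step 8**
Reactants: 10 epoxy alcohol
Product: 11 13α,14α-diol lactone with the 11(20)-methylene
Conditions: Pd2(dba)3·CHCl3 (cat.), PBu3, HCO2H, Et3N, dioxane, rt
Reagents that add atoms: none
Why: Tsuji–Shimizu hydrogenolysis of the alkenyl oxirane: the π-allyl complex (C12–C11–C20) takes hydride from formate at C12, giving the homoallylic C13 alcohol with its configuration retained and restoring the exocyclic methylene.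

**Step 9**
Reactants: 11 diol lactone
Product: 12 methoxyallenyl ketone (C9 ketone, C2/C13/C14 triol, open form)
Conditions: methoxyallene, n-BuLi (4 equiv each), THF, −78 °C; then 11; aq NH4Cl
Reagents that add atoms: 1-methoxyallene (lithiated in the flask), COC=C=C
Why: Acyl-anion-type addition of lithiated methoxyallene to the lactone stops at the tetrahedral alkoxide at −78 °C, so one C3 unit (C8, C7, C6) is added and the temporary ring is opened.

**Step 10**
Reactants: 12 methoxyallenyl ketone
Product: 14 tetraol with (9S) carbinol and terminal alkyne, via silylalkyne tetraol 13 (not isolated)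
Conditions: NaBH4, CeCl3·7H2O, MeOH, −78 °C; then K2CO3, rt
Reagents that add atoms: none
Why: Luche 1,2-reduction under Felkin–Anh control by C10 (hydride anti to the quaternary C1) should give the 9S alcohol, and methanolic carbonate then removes the alkynyl silyl group.

**Step 11**
Reactants: 14 tetraol
Product: 15 tetraacetate (2,9,13,14-tetra-O-acetyl) methoxyallene
Conditions: Ac2O, pyridine, DMAP (cat.), CH2Cl2, rt to 40 °C
Reagents that add atoms: acetic anhydride, CC(=O)OC(C)=O
Why: DMAP-catalysed acetylation installs all four acetates of the target in one operation; no stereocentre is touched.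

**Step 12**
Reactants: 15 tetraacetate methoxyallene
Product: 16 tetraacetate vinyl ketone (C8 ketone, C7=C6 vinyl)
Conditions: aq H2SO4 (5 %), THF, 0 °C
Reagents that add atoms: water, O
Why: Acid hydrolysis of the alkoxyallene (protonation at the central carbon, hydration of the oxocarbenium ion, loss of methanol) unmasks the α'-acetoxy vinyl ketone.

**Step 13**
Reactants: 16 tetraacetate vinyl ketone
Product: 17 β-hydroxy tert-butyl ester (tertiary C8 alcohol bearing vinyl, C17 methyl)
Conditions: tert-butyl 2-bromopropanoate, Zn (activated), THF, 0 °C to rt; aq NH4Cl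
Reagents that add atoms: tert-butyl 2-bromopropanoate, CC(Br)C(=O)OC(C)(C)C
Why: Reformatsky 1,2-addition, with C8 set by the Cornforth/polar Felkin–Anh model (C9–OAc anti to C=O, attack past C9–H) and C17 by a chair transition state with the C9 branch equatorial (methyl syn to the new OH); a minor C17 epimer is removed by chromatography.

**Step 14**
Reactants: 17 β-hydroxy ester
Product: 18 α-(triethylsilyl)vinyl derivative (C5 carries SiEt3, C5=C16)
Conditions: Et3SiH, [Cp*Ru(MeCN)3]PF6 (cat.), CH2Cl2, 0 °C to rt
Reagents that add atoms: triethylsilane, CC[SiH](CC)CC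
Why: Trost Markovnikov hydrosilylation of the terminal alkyne gives the 1,1-disubstituted vinylsilane and leaves alkenes, the free hydroxyl and esters alone.

**Step 15**
Reactants: 18 vinylsilane
Product: 20 iodolactone (γ-lactone C7–O–C18; C6 iodide; C5 vinyl iodide), via vinyl iodide ester 19 (not isolated)
Conditions: NIS, MeCN/ClCH2CN, 0 °C; then I2, rt
Reagents that add atoms: N-iodosuccinimide, O=C1CCC(=O)N1I; iodine, II
Why: Ipso-iododesilylation gives the 2-iodoalkene, and 5-exo iodolactonisation of the tert-butyl ester onto the vinyl group (loss of the tert-butyl group) sets C7 with the iodomethyl group cis to 8-OH and trans to the C9 branch, the kinetic sense known for 3-hydroxypent-4-enoates and also the more stable lactone.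

**Step 16**
Reactants: 20 iodolactone
Product: 21 lactone aldehyde (C6 aldehyde, C5 vinyl iodide)
Conditions: AgBF4, DMSO, rt; then Et3N
Reagents that add atoms: dimethyl sulfoxide, CS(C)=O
Why: Silver-assisted Kornblum oxidation converts the primary iodide into the aldehyde through the alkoxysulfonium salt, while the vinyl iodide is inert.

**Step 17**
Reactants: 21 lactone aldehyde
Product: 22 ten-membered allylic alcohol (6-hydroxy, both C6 epimers)
Conditions: CrCl2 (8 equiv), NiCl2 (cat.), DMSO/THF, rt, slow addition at high dilution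
Reagents that add atoms: none
Why: Intramolecular Nozaki–Hiyama–Kishi coupling of the 2-iodoalkene with the aldehyde forms C5–C6 and closes the ten-membered ring while tolerating the esters and the free tertiary alcohol; the C6 configuration is corrected in steps 18 and 19.

**Step 18**
Reactants: 22 macrocyclic allylic alcohol
Product: 23 6-ketone (5(16)-en-6-one)
Conditions: Dess–Martin periodinane, NaHCO3, CH2Cl2, 0 °C
Reagents that add atoms: none
Why: Dess–Martin oxidation merges both C6 epimers into one α-methylene ketone.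

**Step 19**
Reactants: 23 6-ketone
Product: 24 6-epi alcohol (6-OH on the face opposite to the later chloride)
Conditions: NaBH4, CeCl3·7H2O, MeOH/THF, −78 °C
Reagents that add atoms: none
Why: Luche 1,2-reduction under polar Felkin–Anh control (hydride anti to the C7–O bond of the lactone) should give the alcohol syn to the C7 oxygen.

**Step 20**
Reactants: 24 6-epi alcohol
Product: 25 target, CNP0144558.1
Conditions: PPh3, hexachloroacetone, CH2Cl2, 0 °C
Reagents that add atoms: hexachloroacetone, ClC(Cl)(Cl)C(=O)C(Cl)(Cl)Cl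
Why: Magid deoxychlorination (PPh3/hexachloroacetone) replaces the secondary allylic hydroxyl by chloride through SN2 inversion with little allylic transposition, giving 6S; the tertiary 8-OH does not react.

**Compound list**

1 | but-3-yn-1-ol | C#CCCO | starting material
2 | penta-3,4-dien-1-ol | C=C=CCCO | intermediate
3 | penta-3,4-dienal | C=C=CCC=O | intermediate
4 | (1E)-tert-butyl(dimethyl)(penta-1,3,4-trien-1-yloxy)silane | C=C=C/C=C/O[Si](C)(C)C(C)(C)C | intermediate
5 | ethyl (E)-3-methyl-4-oxobut-2-enoate | CCOC(=O)/C=C(\C)C=O | starting material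
6 | ring A adduct, ethyl 3-(tert-butyldimethylsilyloxy)-2-formyl-2-methyl-6-methylidenecyclohex-4-ene-1-carboxylate (15-Me β, 14-OSi α, H-10 α) | C=C1C=C[C@H](O[Si](C)(C)C(C)(C)C)[C@](C)(C=O)[C@H]1C(=O)OCC | intermediate
7 | hydroxy aldehyde, ethyl 2-formyl-3-hydroxy-2-methyl-6-methylidenecyclohex-4-ene-1-carboxylate (14α-OH) | C=C1C=C[C@H](O)[C@](C)(C=O)[C@H]1C(=O)OCC | intermediate
8 | hydroxy ester, (2S)-carbinol with 4-(trimethylsilyl)but-3-ynyl chain, 14α-OH, C9 ethyl ester | C=C1C=C[C@H](O)[C@](C)([C@@H](O)CCC#C[Si](C)(C)C)[C@H]1C(=O)OCC | intermediate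
9 | temporary lactone, trans-fused γ-lactone C2–O–C9(=O), 14α-OH, 12,13-ene, 11(20)-methylene | C=C1C=C[C@H](O)[C@]2(C)[C@H](CCC#C[Si](C)(C)C)OC(=O)[C@@H]12 | intermediate
10 | 12α,13α-epoxide of 9 (cis to 14α-OH) | C=C1[C@@H]2O[C@@H]2[C@H](O)[C@]3(C)[C@H](CCC#C[Si](C)(C)C)OC(=O)[C@@H]13 | intermediate
11 | 13α,14α-diol lactone with 11(20)-methylene | C=C1C[C@H](O)[C@H](O)[C@]2(C)[C@H](CCC#C[Si](C)(C)C)OC(=O)[C@@H]12 | intermediate
12 | methoxyallenyl ketone, C9 ketone bearing 1-methoxyallenyl (C8, C7, C6), 2,13,14-triol | C=C1C[C@H](O)[C@H](O)[C@](C)([C@@H](O)CCC#C[Si](C)(C)C)[C@H]1C(=O)C(OC)=C=C | intermediate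
13 | silylalkyne tetraol, (9S)-carbinol | C=C1C[C@H](O)[C@H](O)[C@](C)([C@@H](O)CCC#C[Si](C)(C)C)[C@H]1[C@H](O)C(OC)=C=C | intermediate
14 | tetraol, (9S)-carbinol, terminal alkyne, methoxyallene | C=C1C[C@H](O)[C@H](O)[C@](C)([C@@H](O)CCC#C)[C@H]1[C@H](O)C(OC)=C=C | intermediate
15 | 2,9,13,14-tetraacetate methoxyallene | C=C1C[C@H](OC(C)=O)[C@H](OC(C)=O)[C@](C)([C@@H](OC(C)=O)CCC#C)[C@H]1[C@H](OC(C)=O)C(OC)=C=C | intermediate
16 | 2,9,13,14-tetraacetate vinyl ketone (C8 ketone) | C=C1C[C@H](OC(C)=O)[C@H](OC(C)=O)[C@](C)([C@@H](OC(C)=O)CCC#C)[C@H]1[C@H](OC(C)=O)C(=O)C=C | intermediate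
17 | β-hydroxy tert-butyl ester, C8 tertiary alcohol with vinyl, C17 methyl | C=C1C[C@H](OC(C)=O)[C@H](OC(C)=O)[C@](C)([C@@H](OC(C)=O)CCC#C)[C@H]1[C@H](OC(C)=O)[C@@](O)(C=C)[C@@H](C)C(=O)OC(C)(C)C | intermediate
18 | α-(triethylsilyl)vinyl derivative of 17 | C=C1C[C@H](OC(C)=O)[C@H](OC(C)=O)[C@](C)([C@@H](OC(C)=O)CCC(=C)[Si](CC)(CC)CC)[C@H]1[C@H](OC(C)=O)[C@@](O)(C=C)[C@@H](C)C(=O)OC(C)(C)C | intermediate
19 | vinyl iodide ester (C5 iodide) | C=C1C[C@H](OC(C)=O)[C@H](OC(C)=O)[C@](C)([C@@H](OC(C)=O)CCC(I)=C)[C@H]1[C@H](OC(C)=O)[C@@](O)(C=C)[C@@H](C)C(=O)OC(C)(C)C | intermediate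
20 | iodolactone, γ-lactone with 8-OH, 17-methyl, C6 iodide, C5 vinyl iodide | C=C1C[C@H](OC(C)=O)[C@H](OC(C)=O)[C@](C)([C@@H](OC(C)=O)CCC(I)=C)[C@H]1[C@H](OC(C)=O)[C@@]2(O)[C@H](CI)OC(=O)[C@@H]2C | intermediate
21 | lactone aldehyde (C6 aldehyde), C5 vinyl iodide | C=C1C[C@H](OC(C)=O)[C@H](OC(C)=O)[C@](C)([C@@H](OC(C)=O)CCC(I)=C)[C@H]1[C@H](OC(C)=O)[C@@]2(O)[C@H](C=O)OC(=O)[C@@H]2C | intermediate
22 | ten-membered allylic alcohol, 6-hydroxy (both C6 epimers) | C=C1C[C@H](OC(C)=O)[C@H](OC(C)=O)[C@]2(C)[C@@H](OC(C)=O)CCC(=C)C(O)[C@@H]3OC(=O)[C@H](C)[C@@]3(O)[C@@H](OC(C)=O)[C@@H]12 | intermediate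
23 | 6-ketone, 5(16)-en-6-one | C=C1C[C@H](OC(C)=O)[C@H](OC(C)=O)[C@]2(C)[C@@H](OC(C)=O)CCC(=C)C(=O)[C@@H]3OC(=O)[C@H](C)[C@@]3(O)[C@@H](OC(C)=O)[C@@H]12 | intermediate
24 | 6-epi alcohol (6-OH opposite to the chloride of the target) | C=C1C[C@H](OC(C)=O)[C@H](OC(C)=O)[C@]2(C)[C@@H](OC(C)=O)CCC(=C)[C@@H](O)[C@@H]3OC(=O)[C@H](C)[C@@]3(O)[C@@H](OC(C)=O)[C@@H]12 | intermediate
25 | (1S,2S,6S,7R,8R,9S,10S,13S,14R,17R)-2,9,13,14-tetraacetoxy-6-chloro-8-hydroxybriara-5(16),11(20)-dien-18,7-olide (CNP0144558.1) | C=C1C[C@H](OC(C)=O)[C@H](OC(C)=O)[C@]2(C)[C@@H](OC(C)=O)CCC(=C)[C@H](Cl)[C@@H]3OC(=O)[C@H](C)[C@@]3(O)[C@@H](OC(C)=O)[C@@H]12 | target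

**Totals**

Total step count: 20. Longest linear sequence: 20 steps (1 to 25; 5 is purchased).

**Steps most likely to fail**

Step 4 (proposed new method). The activated formyl group may instead undergo Mukaiyama-type 1,2-addition or hetero-cycloaddition with the silyl dienol ether, or facial discrimination may be poor. Fallback, from 4 and 5 back to 9: the cycloaddition is run with an achiral Lewis acid (Me2AlCl, CH2Cl2, −78 °C), a known mode for vinylallenes and enals, to give the racemic ring A adduct F1. Desilylation as in step 5 gives the racemic hydroxy aldehyde F2, and the Grignard addition and lactonisation of step 6 give the racemic lactone F3. Lipase-mediated kinetic resolution of its secondary allylic alcohol (Candida antarctica lipase B, vinyl acetate, MTBE) acetylates one antipode, taken here to be the unwanted one, as the antipodal lactone acetate F4, and leaves 9, which re-enters at step 7. If the wanted antipode is the one acylated, its acetate is methanolysed to 9.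

Step 17. Oligomerisation or transannular strain may prevent closure of the ten-membered ring. Fallback, from 17 back to 22, by a reductive alkyne–aldehyde coupling that needs no vinyl halide: iodolactonisation of 17 (I2, MeCN) gives the alkynyl iodolactone F5, and Kornblum oxidation as in step 16 gives the alkynyl lactone aldehyde F6. Nickel-catalysed reductive macrocyclisation (Ni(cod)2, 1,3-bis(2,6-diisopropylphenyl)imidazol-2-ylidene, Et3SiH, THF, slow addition), which with a bulky carbene ligand joins the internal alkyne carbon to the aldehyde, gives the macrocyclic 6-O-triethylsilyl ether F7. HF·pyridine then gives 22.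

Step 20. Allylic transposition (SN2′) or elimination may compete with direct substitution at the hindered C6. Fallback, from 24 back to 25, using transposition on purpose: rhenium-catalysed 1,3-transposition of the allylic alcohol (Ph3SiOReO3, Et2O, 0 °C) should give the more substituted isomer, the primary 16-hydroxy Δ5(6) alcohol F8. Thionyl chloride in Et2O without base (SNi′) should return chlorine to C6 and regenerate the 5(16)-methylene to give 25. The configuration at C6 is then set by syn delivery on the exposed face of the ring alkene and must be checked.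

**Further compounds**

F1 | step 4 | racemic ring A adduct (relative configuration of 6; the antipode not in the list is drawn) | C=C1C=C[C@@H](O[Si](C)(C)C(C)(C)C)[C@@](C)(C=O)[C@@H]1C(=O)OCC
F2 | step 4 | racemic hydroxy aldehyde (relative configuration of 7; antipode drawn) | C=C1C=C[C@@H](O)[C@@](C)(C=O)[C@@H]1C(=O)OCC
F3 | step 4 | racemic lactone (relative configuration of 9; antipode drawn) | C=C1C=C[C@@H](O)[C@@]2(C)[C@@H](CCC#C[Si](C)(C)C)OC(=O)[C@H]12
F4 | step 4 | antipodal lactone acetate (14-O-acetate of the antipode of 9) | C=C1C=C[C@@H](OC(C)=O)[C@@]2(C)[C@@H](CCC#C[Si](C)(C)C)OC(=O)[C@H]12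
F5 | step 17 | alkynyl iodolactone (as 20, terminal alkyne in place of the vinyl iodide) | C=C1C[C@H](OC(C)=O)[C@H](OC(C)=O)[C@](C)([C@@H](OC(C)=O)CCC#C)[C@H]1[C@H](OC(C)=O)[C@@]2(O)[C@H](CI)OC(=O)[C@@H]2C
F6 | step 17 | alkynyl lactone aldehyde (as 21, terminal alkyne in place of the vinyl iodide) | C=C1C[C@H](OC(C)=O)[C@H](OC(C)=O)[C@](C)([C@@H](OC(C)=O)CCC#C)[C@H]1[C@H](OC(C)=O)[C@@]2(O)[C@H](C=O)OC(=O)[C@@H]2C
F7 | step 17 | macrocyclic 6-O-triethylsilyl ether (both C6 epimers) | C=C1C[C@H](OC(C)=O)[C@H](OC(C)=O)[C@]2(C)[C@@H](OC(C)=O)CCC(=C)C(O[Si](CC)(CC)CC)[C@@H]3OC(=O)[C@H](C)[C@@]3(O)[C@@H](OC(C)=O)[C@@H]12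
F8 | step 20 | primary 16-hydroxy Δ5(6) alcohol (C4 and C7 cis on the ring alkene) | C=C1C[C@H](OC(C)=O)[C@H](OC(C)=O)[C@]2(C)[C@@H](OC(C)=O)CC/C(CO)=C\[C@@H]3OC(=O)[C@H](C)[C@@]3(O)[C@@H](OC(C)=O)[C@@H]12
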